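**Plan**

Retrosynthetic cuts: the acetyl mask on O3, then the ester C–O bond between the C6 benzylic CH2 and rhizonic acid, the C3–O bond of the lactol, the C6–CH2 bond, and the C1–C7a bond of the lactone (CO2).
Enabling feature: on the benzene ring of the phthalide, C6 (the carbon bearing CH2O) lies between the C7 hydroxyl and the C5 methoxy, and the other neighbour of C7 is the fusion carbon C7a. Boron bound to O7 can therefore pass formaldehyde only to C6, never to the equally electron-rich C4.
Forward, rings: the lactone ring is built from 3,5-dimethoxybenzyl alcohol (Br, Li, CO2) and O7 is freed. A six-membered dioxaborin ring is closed across O7/C6, exchanged for a ketal ring, and C3 is oxygenated through its anion.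
Forward, joining: the ketal ring is opened, and rhizonic acid (two steps from methyl 2,4-dihydroxy-3,6-dimethylbenzoate) is attached at the benzylic carbon by a Mitsunobu reaction.
Stereochemistry: the single centre C3 (R) comes from a lipase dynamic kinetic acetylation of the racemising lactol. It travels as the acetate and is bared last by the same lipase without breaking the C3–O bond.

Key step: step 4

Assumption: C3 is the lactol carbon of a pseudo-acid and is taken to hold its configuration only in cold, base-free, non-ionising media, because base or heat opens it to the 2-formylbenzoic acid; its hydroxyl is therefore uncovered in the very last operation.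

**Step 1**
Reactants: 1 3,5-dimethoxybenzyl alcohol
Product: 2 2-bromo-3,5-dimethoxybenzyl alcohol
Conditions: NBS (1.0 equiv), CH2Cl2, 0 °C to rt
Reagents that add atoms: N-bromosuccinimide, O=C1CCC(=O)N1Br
Why: Electrophilic aromatic bromination should go para to one methoxy and ortho to the other (C2) rather than into the crowded C4 site between both methoxy groups, and one equivalent of NBS avoids a second bromination.

**Step 2**
Reactants: 2 2-bromo-3,5-dimethoxybenzyl alcohol
Product: 5 5,7-dimethoxyphthalide, via aryllithium alkoxide 3 (not isolated), via hydroxy acid 4 (not isolated)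
Conditions: n-BuLi (2.2 equiv), THF, −78 °C; CO2; then 2 M HCl, rt
Reagents that add atoms: carbon dioxide, O=C=O
Why: Halogen–metal exchange, carboxylation and lactonisation: the first equivalent of n-BuLi deprotonates the alcohol, the second exchanges bromine for lithium faster than any ring deprotonation, CO2 traps the aryllithium, and acidification lets the ortho-hydroxymethyl benzoic acid close to the five-membered lactone.

**Step 3**
Reactants: 5 5,7-dimethoxyphthalide
Product: 6 7-hydroxy-5-methoxyphthalide
Conditions: BCl3 (1.2 equiv), CH2Cl2, −10 °C to rt; H2O
Reagents that add atoms: none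
Why: Chelation-directed Lewis-acid ether cleavage: BCl3 bridges the lactone carbonyl oxygen and the neighbouring C7 methoxy oxygen in a six-membered chelate, so chloride removes only that methyl group and the C5 ether and the lactone stay intact.

**Step 4**
Reactants: 6 7-hydroxy-5-methoxyphthalide; 7 phenylboronic acid; 8 formaldehyde (as paraformaldehyde)
Product: 10 2-phenyl-4H-1,3,2-dioxaborin fused at C6–C7 of 5-methoxyphthalide (cyclic phenylboronate of 7-hydroxy-6-(hydroxymethyl)-5-methoxyphthalide), via mixed boronate 9 (not isolated)
Conditions: PhB(OH)2 (1.3 equiv), (CH2O)n (excess, in portions), EtCO2H (0.3 equiv), toluene, reflux, Dean–Stark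
Reagents that add atoms: phenylboronic acid 7, OB(O)c1ccccc1; formaldehyde 8, C=O
Why: Azeotropic esterification first hangs the PhB(OH) unit on O7 (9), the still Lewis-acidic boron binds monomeric formaldehyde, and the aldehyde carbon is passed to C6 through a six-membered cyclic transition state (C6–C7–O7–B–O=CH2), after which proton loss restores the arene. The closest known reaction type is the boronic-acid-mediated ortho-specific hydroxymethylation of phenols, which is known to end at 2-phenyl-4H-1,3,2-benzodioxaborins. The only ring closed, the six-membered dioxaborin, is drawn shut as the C6–CH2 bond forms inside the boron template, and azeotropic loss of water from the resulting hydroxyborate makes the closure irreversible. No stereocentre is created. The step needs C6 over C4: both carbons are ortho to the C5 methoxy and ortho or para to O7, but only C6 lies within reach of formaldehyde held on O7-bound boron, and the second ortho position of the phenol is the blocked fusion carbon C7a. Locking the new benzylic oxygen on boron should also stop a second arylation and thermal elimination to an ortho-quinone methide at reflux.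

**Step 5**
Reactants: 10 cyclic phenylboronate
Product: 12 acetonide of 7-hydroxy-6-(hydroxymethyl)-5-methoxyphthalide (2,2-dimethyl-4H-1,3-dioxine ring; O on C7; CH2 on C6), via free diol 11 (not isolated)
Conditions: pinacol (1.1 equiv), acetone, rt; then Me2C(OMe)2, TsOH·H2O (cat.), rt
Reagents that add atoms: 2,2-dimethoxypropane, COC(C)(C)OC
Why: Boronic ester exchange followed by ketalisation: pinacol forms the stronger dialkyl boronate and frees the phenol and benzylic alcohol, which 2,2-dimethoxypropane and acid tie up at once as a six-membered ketal, the base-stable mask needed for the anion chemistry.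

**Step 6**
Reactants: 12 acetonide
Product: 14 (±)-3-hydroxy derivative of 12 (racemic lactol), via potassium C3 anion 13 (not isolated)
Conditions: KN(SiMe3)2 (1.15 equiv), THF, −78 °C; cannulated into 2-(phenylsulfonyl)-3-phenyloxaziridine (1.5 equiv), THF, −78 °C; AcOH quench
Reagents that add atoms: 2-(phenylsulfonyl)-3-phenyloxaziridine, O=S(=O)(N1OC1c1ccccc1)c1ccccc1
Why: Davis oxidation of a stabilised carbanion: C3–H is the only acidic C–H (benzylic, next to the ring oxygen and conjugated through the arene with the lactone carbonyl), its anion takes electrophilic oxygen from the N-sulfonyloxaziridine, inverse addition keeps the anion away from the oxidised product, and the new C3 centre forms racemic, which is harmless because the lactol equilibrates.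

**Step 7**
Reactants: 14 racemic lactol
Product: 15 (3R)-3-acetoxy derivative of 12
Conditions: immobilised Burkholderia cepacia lipase, vinyl acetate (4 equiv), Et3N (0.2 equiv), toluene, 40 °C
Reagents that add atoms: vinyl acetate, C=COC(C)=O
Why: Lipase-catalysed dynamic kinetic resolution of a pseudo-acid lactol, known for hydroxybutenolides: Et3N keeps both lactol enantiomers in rapid exchange through the open formyl carboxylate while the enzyme acetylates one irreversibly, and the empirical size rule for secondary alcohols (benzo ring large, ring oxygen medium) predicts the R acetate, which fixes C3.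

**Step 8**
Reactants: 15 (3R)-acetate acetonide
Product: 16 (3R)-3-acetoxy-7-hydroxy-6-(hydroxymethyl)-5-methoxyphthalide
Conditions: AcOH–H2O–THF (3:1:1), 40 °C
Reagents that add atoms: none
Why: Acid-catalysed ketal hydrolysis: the aryl alkyl ketal ionises far more easily than the C3 acylal, whose cation is destabilised by the lactone carbonyl, and phthalidyl esters are most stable in weakly acidic water, so C3 should stay R.

**Step 9**
Reactants: 17 methyl 2,4-dihydroxy-3,6-dimethylbenzoate
Product: 18 methyl 2-hydroxy-4-methoxy-3,6-dimethylbenzoate (methyl rhizonate)
Conditions: MeI (1.1 equiv), K2CO3 (1.2 equiv), acetone, reflux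
Reagents that add atoms: iodomethane, CI
Why: Williamson etherification: the 2-OH is tied to the ester carbonyl by a hydrogen bond and flanked by the C3 methyl, so only the free 4-OH should be methylated with about one equivalent of MeI.

**Step 10**
Reactants: 18 methyl rhizonate
Product: 19 2-hydroxy-4-methoxy-3,6-dimethylbenzoic acid (rhizonic acid)
Conditions: KOH (5 equiv), DMSO–H2O, 90 °C; then cold 1 M HCl, 0 °C
Reagents that add atoms: potassium hydroxide, [K+].[OH-]
Why: Saponification of a doubly ortho-substituted benzoate needs poorly solvated hydroxide in aqueous DMSO, and cold acidification avoids decarboxylation of the electron-rich salicylic acid.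

**Step 11**
Reactants: 16 (3R)-3-acetoxy-7-hydroxy-6-(hydroxymethyl)-5-methoxyphthalide; 19 rhizonic acid
Product: 20 [(3R)-3-acetoxy-7-hydroxy-5-methoxyphthalid-6-yl]methyl 2-hydroxy-4-methoxy-3,6-dimethylbenzoate
Conditions: PPh3 (1.3 equiv), DIAD (1.3 equiv), THF, 0 °C to rt
Reagents that add atoms: none
Why: Mitsunobu esterification: the primary benzylic alcohol is activated as its alkoxyphosphonium salt and the hindered acid only has to act as an oxygen nucleophile at CH2, free phenols on either partner are known to be tolerated because the carboxylic acid is far more acidic, and C3 is not touched.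

**Step 12**
Reactants: 20 (3R)-acetate
Product: 21 [(3R)-3,7-dihydroxy-5-methoxyphthalid-6-yl]methyl 2-hydroxy-4-methoxy-3,6-dimethylbenzoate (CNP0398000.1)
Conditions: immobilised Burkholderia cepacia lipase, n-BuOH (5 equiv), MTBE, 5 °C; filtration, evaporation below 10 °C
Reagents that add atoms: none
Why: Lipase-catalysed alcoholysis: the enzyme that makes the R acetate also accepts it (microscopic reversibility) and attacks the acetyl carbonyl, so the acyl–oxygen bond breaks and the C3–O bond keeps its R configuration, while the cold, base-free medium should hold back lactol ring opening and loss of rhizonate, and the hindered benzoate is no lipase substrate.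

**Compound list**

1 | 3,5-dimethoxybenzyl alcohol | COc1cc(CO)cc(OC)c1 | starting material
2 | 2-bromo-3,5-dimethoxybenzyl alcohol | COc1cc(CO)c(Br)c(OC)c1 | intermediate
3 | lithium (2-lithio-3,5-dimethoxyphenyl)methoxide | [Li]OCc1cc(OC)cc(OC)c1[Li] | intermediate
4 | 2-(hydroxymethyl)-4,6-dimethoxybenzoic acid | COc1cc(CO)c(C(=O)O)c(OC)c1 | intermediate
5 | 5,7-dimethoxyphthalide | COc1cc2c(c(OC)c1)C(=O)OC2 | intermediate
6 | 7-hydroxy-5-methoxyphthalide | COc1cc2c(c(O)c1)C(=O)OC2 | intermediate
7 | phenylboronic acid | OB(O)c1ccccc1 | starting material
8 | formaldehyde (as paraformaldehyde) | C=O | starting material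
9 | 5-methoxyphthalid-7-yl hydrogen phenylboronate | COc1cc2c(c(OB(O)c3ccccc3)c1)C(=O)OC2 | intermediate
10 | cyclic phenylboronate (2-phenyl-4H-1,3,2-dioxaborin) of 7-hydroxy-6-(hydroxymethyl)-5-methoxyphthalide | COc1cc2c(c3c1COB(c1ccccc1)O3)C(=O)OC2 | intermediate
11 | 7-hydroxy-6-(hydroxymethyl)-5-methoxyphthalide | COc1cc2c(c(O)c1CO)C(=O)OC2 | intermediate
12 | acetonide of 11 (2,2-dimethyl-4H-1,3-dioxine ring across O7 and the C6 CH2) | COc1cc2c(c3c1COC(C)(C)O3)C(=O)OC2 | intermediate
13 | potassium salt of the C3 anion of 12 | COc1cc2c(c3c1COC(C)(C)O3)C(=O)O[CH-]2.[K+] | intermediate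
14 | (±)-3-hydroxy derivative of 12 | COc1cc2c(c3c1COC(C)(C)O3)C(=O)OC2O | intermediate
15 | (3R)-3-acetoxy derivative of 12 | COc1cc2c(c3c1COC(C)(C)O3)C(=O)O[C@H]2OC(C)=O | intermediate
16 | (3R)-3-acetoxy-7-hydroxy-6-(hydroxymethyl)-5-methoxyphthalide | COc1cc2c(c(O)c1CO)C(=O)O[C@H]2OC(C)=O | intermediate
17 | methyl 2,4-dihydroxy-3,6-dimethylbenzoate | COC(=O)c1c(C)cc(O)c(C)c1O | starting material
18 | methyl 2-hydroxy-4-methoxy-3,6-dimethylbenzoate | COC(=O)c1c(C)cc(OC)c(C)c1O | intermediate
19 | 2-hydroxy-4-methoxy-3,6-dimethylbenzoic acid | COc1cc(C)c(C(=O)O)c(O)c1C | intermediate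
20 | [(3R)-3-acetoxy-7-hydroxy-5-methoxyphthalid-6-yl]methyl 2-hydroxy-4-methoxy-3,6-dimethylbenzoate | COc1cc(C)c(C(=O)OCc2c(OC)cc3c(c2O)C(=O)O[C@H]3OC(C)=O)c(O)c1C | intermediate
21 | [(3R)-3,7-dihydroxy-5-methoxyphthalid-6-yl]methyl 2-hydroxy-4-methoxy-3,6-dimethylbenzoate | COc1cc(C)c(C(=O)OCc2c(OC)cc3c(c2O)C(=O)O[C@H]3O)c(O)c1C | target

**Totals**

Total step count: 12.
Longest linear sequence: 10 (steps 1–8, 11, 12).

**Steps most likely to fail**

Step 12. The liberated lactol may lose configurational purity by ring–chain tautomerism during or after the alcoholysis, or the lipase may turn over the bulky ester too slowly. The fallback gives up stereoretentive unmasking for physical separation and sets out from 20. The acetate is hydrolysed without regard to configuration with 0.5 M HCl in aqueous THF at rt to the racemic lactol F1. Its enantiomers are then separated by preparative supercritical-fluid chromatography on an immobilised amylose carbamate phase at sub-ambient temperature, with cold collection. The S lactol F2 is left to re-equilibrate to F1 in warm solvent and is recycled. The R fraction is 21, where the route is rejoined.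

Step 6. The C3 anion may condense with lactone that is not yet deprotonated, or add to the ring-opened aldehyde carboxylate that arises on oxygen transfer. The fallback avoids carbanion chemistry and sets out from 12.
- KOH in aqueous THF opens the lactone to the potassium hydroxy carboxylate F3.
- MeI in DMF alkylates F3 to the hydroxy ester F4, which is oxidised without delay to forestall relactonisation.
- MnO2 in CH2Cl2 converts F4 into the formyl ester F5.
- LiOH in aqueous THF at 0 °C, helped by the neighbouring formyl group, gives the lithium formyl carboxylate F6.
- Acidification to pH 4 with dilute HCl closes F6 to the lactol, and the route is rejoined at 14.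

Step 7. Acyl transfer may be slow or poorly selective if the enzyme pocket rejects the tricyclic lactol. The sense of selection may also run against the empirical rule, or racemisation may lag behind acylation. The fallback replaces the enzyme by small-molecule Lewis-base catalysis and sets out from 14. It is an acylative dynamic kinetic resolution, of the type known for lactols, with benzotetramisole, acetic anhydride and i-Pr2NEt in toluene at 0 °C. Both catalyst enantiomers are available, so the one that delivers the R acetate is chosen. The reaction leads directly to 15, where the route is rejoined.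

**Further compounds**

F1 | step 12 | racemic (3,7-dihydroxy-5-methoxyphthalid-6-yl)methyl 2-hydroxy-4-methoxy-3,6-dimethylbenzoate | COc1cc(C)c(C(=O)OCc2c(OC)cc3c(c2O)C(=O)OC3O)c(O)c1C
F2 | step 12 | [(3S)-3,7-dihydroxy-5-methoxyphthalid-6-yl]methyl 2-hydroxy-4-methoxy-3,6-dimethylbenzoate | COc1cc(C)c(C(=O)OCc2c(OC)cc3c(c2O)C(=O)O[C@@H]3O)c(O)c1C
F3 | step 6 | potassium 7-(hydroxymethyl)-5-methoxy-2,2-dimethyl-4H-1,3-benzodioxine-8-carboxylate | [K+].[O-]C(=O)c1c(CO)cc(OC)c2c1OC(C)(C)OC2
F4 | step 6 | methyl 7-(hydroxymethyl)-5-methoxy-2,2-dimethyl-4H-1,3-benzodioxine-8-carboxylate | COC(=O)c1c(CO)cc(OC)c2c1OC(C)(C)OC2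
F5 | step 6 | methyl 7-formyl-5-methoxy-2,2-dimethyl-4H-1,3-benzodioxine-8-carboxylate | COC(=O)c1c(C=O)cc(OC)c2c1OC(C)(C)OC2
F6 | step 6 | lithium 7-formyl-5-methoxy-2,2-dimethyl-4H-1,3-benzodioxine-8-carboxylate | [Li+].[O-]C(=O)c1c(C=O)cc(OC)c2c1OC(C)(C)OC2
F0 | step 7 | none | none
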